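**Plan**

- Retrosynthesis first cuts the oxolane O1–C2 bond. C2 is the end of a pentadienyl unit (C2 plus the four butadienyl carbons C4′–C1′) that runs on into the isocoumarin C3=C4. The O1–C2 bond can therefore be closed, and reopened, through a cation spread over these five carbons, and the diene forms in the same event by allylic transposition.
- The acyclic precursor, a 1,4-dien-3-ol, is cut at the carbinol bond C3′–C4′ into an isocoumarinyl enal and a six-carbon (E)-iodoalkene syn-1,3-diol. The enal is cut at C1′=C2′ (Wittig), and the pyranone at O2–C1 and C3–C4 back to a chlorinated orsellinate and a diethoxyacetyl unit.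
- Forward order: the pyranone ring is made first, the chain is joined at the carbinol carbon, and the oxolane ring is closed last, followed only by desilylation.
- Stereochemistry: C5 comes from ethyl (3S)-3-hydroxybutanoate. C3 is set by a chelation-controlled syn-1,3-reduction. C2 is set in the ring closure by the two centres already present (dienyl trans to 3-OH, cis to 5-Me). Both diene bonds are (E) from the enal and from the extended cation. The carbinol centre made in the coupling is not controlled and is destroyed.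

Key step: step 11

Assumption: the (2R) configuration, with the dienyl group trans to the C3 hydroxyl and cis to the C5 methyl group, is taken to be the more stable C2 epimer of the pentadienylic ether, so that reversible ionisation in step 11 should converge on it.

**Route**

Step 1
Reactants: 1 methyl 2,4-dihydroxy-6-methylbenzoate (methyl orsellinate)
Product: 2 methyl 3-chloro-4,6-dihydroxy-2-methylbenzoate
Conditions: SO2Cl2 (1.05 equiv), Et2O, 0 °C to rt
Reagents that add atoms: sulfuryl chloride, O=S(=O)(Cl)Cl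
Why: Electrophilic aromatic chlorination should go to the ring position para to the chelated 2-OH and ortho to the 4-OH, which becomes C5 of the isocoumarin; the isomer chlorinated between the two hydroxyls is the expected minor product and is to be removed by crystallisation.

Step 2
Reactants: 2 methyl 3-chloro-4,6-dihydroxy-2-methylbenzoate
Product: 3 methyl 3-chloro-2-methyl-4,6-bis[(triisopropylsilyl)oxy]benzoate
Conditions: TIPSOTf (2.4 equiv), 2,6-lutidine, CH2Cl2, 0 °C to rt
Reagents that add atoms: triisopropylsilyl trifluoromethanesulfonate, CC(C)[Si](C(C)C)(C(C)C)OS(=O)(=O)C(F)(F)F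
Why: Silyl triflate silylation covers both phenols, including the hydrogen-bonded one, as aryl TIPS ethers that tolerate amide bases and aqueous acid and can be removed by fluoride at the end.

Step 3
Reactants: 3 methyl 3-chloro-2-methyl-4,6-bis[(triisopropylsilyl)oxy]benzoate; 4 1-(diethoxyacetyl)piperidine
Product: 6 methyl 3-chloro-2-(3,3-diethoxy-2-oxopropyl)-4,6-bis[(triisopropylsilyl)oxy]benzoate, via benzylic lithium species 5 (not isolated)
Conditions: LDA (1.2 equiv), THF, −78 °C; then 4, −78 to −30 °C; AcOH quench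
Reagents that add atoms: none
Why: Lateral lithiation of the o-toluate, made possible by the ortho ester, followed by acylation with an α,α-dialkoxy amide whose tetrahedral adduct holds until work-up, should give the α-keto acetal without over-addition.

Step 4
Reactants: 6 methyl 3-chloro-2-(3,3-diethoxy-2-oxopropyl)-4,6-bis[(triisopropylsilyl)oxy]benzoate
Product: 7 5-chloro-1-oxo-6,8-bis[(triisopropylsilyl)oxy]-1H-isochromene-3-carbaldehyde
Conditions: TFA/H2O (9:1), CH2Cl2, 0 °C to rt
Reagents that add atoms: water, O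
Why: Acetal hydrolysis frees a 1,2-dicarbonyl whose benzylic enol acylates on the neighbouring ester (6-exo-trig, loss of methanol), an acid-mediated enol-lactonisation driven by formation of the aromatic pyranone ring.

Step 5
Reactants: 7 5-chloro-1-oxo-6,8-bis[(triisopropylsilyl)oxy]-1H-isochromene-3-carbaldehyde; 8 (triphenylphosphoranylidene)acetaldehyde
Product: 9 (2E)-3-{5-chloro-1-oxo-6,8-bis[(triisopropylsilyl)oxy]-1H-isochromen-3-yl}prop-2-enal
Conditions: 8 (1.2 equiv), toluene, 60 °C
Reagents that add atoms: none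
Why: Wittig reaction of a stabilised ylide with the electron-poor aldehyde should give the (E)-enal, which is less reactive than 7 toward a second homologation.

Step 6
Reactants: 10 ethyl (3S)-3-hydroxybutanoate
Product: 11 (3S)-3-hydroxy-N-methoxy-N-methylbutanamide
Conditions: MeNH(OMe)·HCl (1.5 equiv), i-PrMgCl (4 equiv), THF, −20 to 0 °C
Reagents that add atoms: N,O-dimethylhydroxylamine hydrochloride, CNOC.Cl
Why: Aminolysis of the ester by the magnesium amide gives the Weinreb amide without touching the carbinol stereocentre, the future oxolane C5.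

Step 7
Reactants: 11 (3S)-3-hydroxy-N-methoxy-N-methylbutanamide; 12 (E)-1,2-bis(tributylstannyl)ethene
Product: 14 (1E,5S)-5-hydroxy-1-(tributylstannyl)hex-1-en-3-one, via (E)-2-(tributylstannyl)vinyllithium 13 (not isolated)
Conditions: 12 (2.4 equiv), n-BuLi (2.3 equiv), THF, −78 °C; then 11, −78 to −40 °C; AcOH quench
Reagents that add atoms: none
Why: Tin–lithium exchange gives the (E)-stannylvinyllithium with retention, and its acylation by the Weinreb amide stops at the ketone because the chelated tetrahedral adduct survives until work-up (one equivalent is spent on the hydroxyl).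

Step 8
Reactants: 14 (1E,5S)-5-hydroxy-1-(tributylstannyl)hex-1-en-3-one
Product: 16 (1E,3S,5S)-1-(tributylstannyl)hex-1-ene-3,5-diol, via diethylboron chelate 15 (not isolated)
Conditions: Et2BOMe (1.1 equiv), THF/MeOH (4:1), −78 °C; NaBH4, −78 °C; then MeOH, co-evaporation
Reagents that add atoms: none
Why: In this Narasaka–Prasad reduction, hydride attacks the six-membered boron chelate axially from outside, which gives the syn-1,3-diol and so sets the future oxolane C3 as (S) by 1,3-induction from C5; chelation also directs 1,2- over 1,4-reduction.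

Step 9
Reactants: 16 (1E,3S,5S)-1-(tributylstannyl)hex-1-ene-3,5-diol
Product: 17 (1E,3S,5S)-1-iodohex-1-ene-3,5-diol
Conditions: I2 (1.05 equiv), CH2Cl2, 0 °C; aq. KF work-up
Reagents that add atoms: iodine, II
Why: Iododestannylation takes place at the ipso carbon with retention of the (E) geometry and is much faster than any reaction of iodine with the hydroxyls.

Step 10
Reactants: 9 (2E)-3-{5-chloro-1-oxo-6,8-bis[(triisopropylsilyl)oxy]-1H-isochromen-3-yl}prop-2-enal; 17 (1E,3S,5S)-1-iodohex-1-ene-3,5-diol
Product: 18 5-chloro-3-[(1E,4E,6S,8S)-3,6,8-trihydroxynona-1,4-dien-1-yl]-6,8-bis[(triisopropylsilyl)oxy]-1H-isochromen-1-one (both epimers at the carbinol C3 of the chain)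
Conditions: CrCl2 (6 equiv), NiCl2 (2 mol %), DMSO/THF, rt; buffered (pH 8) serinate work-up
Reagents that add atoms: none
Why: In the Nozaki–Hiyama–Kishi coupling, Ni(0) inserts into the C–I bond and transmetalation gives an alkenylchromium(III) that adds 1,2 to the enal in the presence of the lactone, the aryl chloride and the free hydroxyls; the new carbinol centre is not controlled and need not be.

Step 11
Reactants: 18 5-chloro-3-[(1E,4E,6S,8S)-3,6,8-trihydroxynona-1,4-dien-1-yl]-6,8-bis[(triisopropylsilyl)oxy]-1H-isochromen-1-one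
Product: 20 5-chloro-3-[(1E,3E)-4-[(2R,3S,5S)-3-hydroxy-5-methyloxolan-2-yl]buta-1,3-dien-1-yl]-6,8-bis[(triisopropylsilyl)oxy]-1H-isochromen-1-one, via pentadienyl cation 19 (not isolated)
Conditions: Re2O7 (5 mol %), CH2Cl2 (0.01 M), 0 °C to rt; then Et3N
Reagents that add atoms: none
Why: The perrhenate ester of the bis-allylic alcohol ionises to pentadienyl cation 19, delocalised over chain carbons C1–C5 and into the isocoumarin C3=C4, and the C8 hydroxyl captures the C5 terminus, which forms the O1–C2 bond and shifts the double bond into conjugation. The closest known reaction type is the Re2O7-catalysed allylic transposition and dehydrative cycloetherification of hydroxy allylic alcohols, which runs under thermodynamic control. The oxolane closes in the 5-exo mode with the allyl π-system outside the ring, whereas attack by the C6 hydroxyl would need an oxirane or a cis-configured dihydrofuran and, being reversible, should drain back. The new stereocentre C2 is controlled by the ring substituents already present, since the dienyl group should settle trans to the C3 hydroxyl and cis to the C5 methyl group in both the envelope transition state and the product, and re-ionisation of the pentadienylic ether lets the minor epimer and both carbinol epimers of 18 converge. The (E,E) geometry follows from capture of the extended cation and is also the stable one. The step needs the cation to be trapped faster than it loses a proton or shifts a hydride, which high dilution and the five-membered transition state should secure.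

Step 12
Reactants: 20 5-chloro-3-[(1E,3E)-4-[(2R,3S,5S)-3-hydroxy-5-methyloxolan-2-yl]buta-1,3-dien-1-yl]-6,8-bis[(triisopropylsilyl)oxy]-1H-isochromen-1-one
Product: 21 5-chloro-6,8-dihydroxy-3-[(1E,3E)-4-[(2R,3S,5S)-3-hydroxy-5-methyloxolan-2-yl]buta-1,3-dien-1-yl]-1H-isochromen-1-one
Conditions: TBAF (2.5 equiv), AcOH (2.5 equiv), THF, 0 °C
Reagents that add atoms: none
Why: Buffered fluoride cleaves the two aryl silyl ethers under non-acidic conditions that should leave the pentadienylic ether, the lactone and the secondary alcohol untouched.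

**Compound list**

1 | methyl 2,4-dihydroxy-6-methylbenzoate (methyl orsellinate) | COC(=O)c1c(C)cc(O)cc1O | starting material
2 | methyl 3-chloro-4,6-dihydroxy-2-methylbenzoate | COC(=O)c1c(C)c(Cl)c(O)cc1O | intermediate
3 | methyl 3-chloro-2-methyl-4,6-bis[(triisopropylsilyl)oxy]benzoate | COC(=O)c1c(C)c(Cl)c(O[Si](C(C)C)(C(C)C)C(C)C)cc1O[Si](C(C)C)(C(C)C)C(C)C | intermediate
4 | 1-(diethoxyacetyl)piperidine | CCOC(OCC)C(=O)N1CCCCC1 | starting material
5 | benzylic lithium species of 3 (not isolated) | COC(=O)c1c(C[Li])c(Cl)c(O[Si](C(C)C)(C(C)C)C(C)C)cc1O[Si](C(C)C)(C(C)C)C(C)C | intermediate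
6 | methyl 3-chloro-2-(3,3-diethoxy-2-oxopropyl)-4,6-bis[(triisopropylsilyl)oxy]benzoate | CCOC(OCC)C(=O)Cc1c(Cl)c(O[Si](C(C)C)(C(C)C)C(C)C)cc(O[Si](C(C)C)(C(C)C)C(C)C)c1C(=O)OC | intermediate
7 | 5-chloro-1-oxo-6,8-bis[(triisopropylsilyl)oxy]-1H-isochromene-3-carbaldehyde | O=Cc1cc2c(Cl)c(O[Si](C(C)C)(C(C)C)C(C)C)cc(O[Si](C(C)C)(C(C)C)C(C)C)c2c(=O)o1 | intermediate
8 | (triphenylphosphoranylidene)acetaldehyde | O=CC=P(c1ccccc1)(c1ccccc1)c1ccccc1 | starting material
9 | (2E)-3-{5-chloro-1-oxo-6,8-bis[(triisopropylsilyl)oxy]-1H-isochromen-3-yl}prop-2-enal | O=C/C=C/c1cc2c(Cl)c(O[Si](C(C)C)(C(C)C)C(C)C)cc(O[Si](C(C)C)(C(C)C)C(C)C)c2c(=O)o1 | intermediate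
10 | ethyl (3S)-3-hydroxybutanoate | C[C@H](O)CC(=O)OCC | starting material
11 | (3S)-3-hydroxy-N-methoxy-N-methylbutanamide | C[C@H](O)CC(=O)N(C)OC | intermediate
12 | (E)-1,2-bis(tributylstannyl)ethene | CCCC[Sn](CCCC)(CCCC)/C=C/[Sn](CCCC)(CCCC)CCCC | starting material
13 | (E)-2-(tributylstannyl)vinyllithium (not isolated) | [Li]/C=C/[Sn](CCCC)(CCCC)CCCC | intermediate
14 | (1E,5S)-5-hydroxy-1-(tributylstannyl)hex-1-en-3-one | C[C@H](O)CC(=O)/C=C/[Sn](CCCC)(CCCC)CCCC | intermediate
15 | diethylboron chelate of 14 (not isolated) | C[C@H]1CC(/C=C/[Sn](CCCC)(CCCC)CCCC)=[O+][B-](CC)(CC)O1 | intermediate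
16 | (1E,3S,5S)-1-(tributylstannyl)hex-1-ene-3,5-diol | C[C@H](O)C[C@H](O)/C=C/[Sn](CCCC)(CCCC)CCCC | intermediate
17 | (1E,3S,5S)-1-iodohex-1-ene-3,5-diol | C[C@H](O)C[C@H](O)/C=C/I | intermediate
18 | 5-chloro-3-[(1E,4E,6S,8S)-3,6,8-trihydroxynona-1,4-dien-1-yl]-6,8-bis[(triisopropylsilyl)oxy]-1H-isochromen-1-one | C[C@H](O)C[C@H](O)/C=C/C(O)/C=C/c1cc2c(Cl)c(O[Si](C(C)C)(C(C)C)C(C)C)cc(O[Si](C(C)C)(C(C)C)C(C)C)c2c(=O)o1 | intermediate
19 | pentadienyl cation from 18 (not isolated) | C[C@H](O)C[C@H](O)/C=C/[CH+]/C=C/c1cc2c(Cl)c(O[Si](C(C)C)(C(C)C)C(C)C)cc(O[Si](C(C)C)(C(C)C)C(C)C)c2c(=O)o1 | intermediate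
20 | 5-chloro-3-[(1E,3E)-4-[(2R,3S,5S)-3-hydroxy-5-methyloxolan-2-yl]buta-1,3-dien-1-yl]-6,8-bis[(triisopropylsilyl)oxy]-1H-isochromen-1-one | C[C@H]1C[C@H](O)[C@@H](/C=C/C=C/c2cc3c(Cl)c(O[Si](C(C)C)(C(C)C)C(C)C)cc(O[Si](C(C)C)(C(C)C)C(C)C)c3c(=O)o2)O1 | intermediate
21 | 5-chloro-6,8-dihydroxy-3-[(1E,3E)-4-[(2R,3S,5S)-3-hydroxy-5-methyloxolan-2-yl]buta-1,3-dien-1-yl]-1H-isochromen-1-one | C[C@H]1C[C@H](O)[C@@H](/C=C/C=C/c2cc3c(Cl)c(O)cc(O)c3c(=O)o2)O1 | target

**Step count**

Total steps: 12. Longest linear sequence: 8 (steps 1–5, 10, 11, 12).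

**Steps most likely to fail**

Step 11. The pentadienyl cation may leak away before ring closure, by a 1,2-hydride shift from the neighbouring carbinol carbon or by proton loss (both ending in a ketone), by 4π-electrocyclisation, or by oligomerisation. Convergence of the C2 epimers may also be incomplete. The fallback sets out from 18 and closes the ring by anionic chemistry before any cation is made. Oxidation of the bis-allylic alcohol with MnO2 would give the cross-conjugated dienone 5-chloro-3-[(1E,4E,6S,8S)-6,8-dihydroxy-3-oxonona-1,4-dien-1-yl]-6,8-bis[(triisopropylsilyl)oxy]-1H-isochromen-1-one F1. A reversible, base-mediated 5-exo oxa-Michael addition of the C8 hydroxyl (DBU, CH2Cl2) should then give the 2,3-trans-2,5-cis oxolanyl enone 5-chloro-3-[(1E)-4-[(2R,3S,5S)-3-hydroxy-5-methyloxolan-2-yl]-3-oxobut-1-en-1-yl]-6,8-bis[(triisopropylsilyl)oxy]-1H-isochromen-1-one F2. Luche reduction would give the allylic alcohol 5-chloro-3-[(1E)-3-hydroxy-4-[(2R,3S,5S)-3-hydroxy-5-methyloxolan-2-yl]but-1-en-1-yl]-6,8-bis[(triisopropylsilyl)oxy]-1H-isochromen-1-one F3. Acid-catalysed dehydration of this allylic alcohol (PPTS, toluene, 60 °C), which only requires proton loss from the adjacent methylene group, would bring the route back at 20.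

Step 4. Enol-lactonisation onto the doubly ortho-substituted ester may stall at the keto ester or aldehyde hydrate, and the silyl ether next to the carbonyl may be lost under aqueous acid. The fallback sets out from 3 and brings in the aldehyde by oxidation after ring closure. Lithiation to 5 and acylation with N-methoxy-N-methylacetamide would give the methyl ketone methyl 3-chloro-2-(2-oxopropyl)-4,6-bis[(triisopropylsilyl)oxy]benzoate F4. Enolate O-acylation (NaH, THF) should close the lactone to 5-chloro-3-methyl-6,8-bis[(triisopropylsilyl)oxy]-1H-isochromen-1-one F5. Oxidation of the activated 3-methyl group with SeO2 (dioxane, 100 °C) would rejoin the route at 7.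

Step 7. The stannylvinyllithium may be consumed by proton transfer, the tin group may be lost from the β-stannyl enone on work-up, and the liberated hydroxylamine may add in conjugate fashion. The fallback sets out from 11 and carries the two vinyl carbons as an alkyne. Addition of lithium (trimethylsilyl)acetylide would give the ynone (5S)-5-hydroxy-1-(trimethylsilyl)hex-1-yn-3-one F6. The same boron-chelate syn-reduction would give (3S,5S)-1-(trimethylsilyl)hex-1-yne-3,5-diol F7, and K2CO3 in methanol would give (3S,5S)-hex-1-yne-3,5-diol F8. Hydrozirconation with Cp2Zr(H)Cl (excess) followed by iodinolysis would return to the route at 17.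

Further compounds
F1 | step 11 | 5-chloro-3-[(1E,4E,6S,8S)-6,8-dihydroxy-3-oxonona-1,4-dien-1-yl]-6,8-bis[(triisopropylsilyl)oxy]-1H-isochromen-1-one | C[C@H](O)C[C@H](O)/C=C/C(=O)/C=C/c1cc2c(Cl)c(O[Si](C(C)C)(C(C)C)C(C)C)cc(O[Si](C(C)C)(C(C)C)C(C)C)c2c(=O)o1
F2 | step 11 | 5-chloro-3-[(1E)-4-[(2R,3S,5S)-3-hydroxy-5-methyloxolan-2-yl]-3-oxobut-1-en-1-yl]-6,8-bis[(triisopropylsilyl)oxy]-1H-isochromen-1-one | C[C@H]1C[C@H](O)[C@@H](CC(=O)/C=C/c2cc3c(Cl)c(O[Si](C(C)C)(C(C)C)C(C)C)cc(O[Si](C(C)C)(C(C)C)C(C)C)c3c(=O)o2)O1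
F3 | step 11 | 5-chloro-3-[(1E)-3-hydroxy-4-[(2R,3S,5S)-3-hydroxy-5-methyloxolan-2-yl]but-1-en-1-yl]-6,8-bis[(triisopropylsilyl)oxy]-1H-isochromen-1-one | C[C@H]1C[C@H](O)[C@@H](CC(O)/C=C/c2cc3c(Cl)c(O[Si](C(C)C)(C(C)C)C(C)C)cc(O[Si](C(C)C)(C(C)C)C(C)C)c3c(=O)o2)O1
F4 | step 4 | methyl 3-chloro-2-(2-oxopropyl)-4,6-bis[(triisopropylsilyl)oxy]benzoate | COC(=O)c1c(CC(C)=O)c(Cl)c(O[Si](C(C)C)(C(C)C)C(C)C)cc1O[Si](C(C)C)(C(C)C)C(C)C
F5 | step 4 | 5-chloro-3-methyl-6,8-bis[(triisopropylsilyl)oxy]-1H-isochromen-1-one | Cc1cc2c(Cl)c(O[Si](C(C)C)(C(C)C)C(C)C)cc(O[Si](C(C)C)(C(C)C)C(C)C)c2c(=O)o1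
F6 | step 7 | (5S)-5-hydroxy-1-(trimethylsilyl)hex-1-yn-3-one | C[C@H](O)CC(=O)C#C[Si](C)(C)C
F7 | step 7 | (3S,5S)-1-(trimethylsilyl)hex-1-yne-3,5-diol | C[C@H](O)C[C@H](O)C#C[Si](C)(C)C
F8 | step 7 | (3S,5S)-hex-1-yne-3,5-diol | C[C@H](O)C[C@H](O)C#C
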